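**Plan**
- The retrosynthesis first releases the C1 carboxyl of ring B from a benzyl ester. It then cuts the depside C(=O)–O bond between the ring A carbonyl and O4 of ring B, giving 2,4-dimethoxy-6-pentylbenzoic acid and benzyl 4-hydroxy-2-methoxy-6-propylbenzoate.
- Ring B carries a carboxyl at C1, oxygen at C2 and C4, and propyl at C6, which is the pattern of a folded tetraketide. It is therefore opened at the C1–C6 bond to an acyclic diketo-dioxinone whose acetonide holds the C1 carboxyl and O2 together.
- That chain is cut at two CH2–C(=O) bonds into 2,2,6-trimethyl-1,3-dioxin-4-one, an acetyl unit and a butanoyl unit.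
- Forward, the chain is joined in steps 1–3, ring B closes by aldol aromatisation in step 4, and O4, O2 and the carboxyl are addressed one at a time in steps 5–8. Ring A comes ready-made from olivetol and is methylated, formylated and oxidised in steps 9–11. Esterification (step 12) and hydrogenolysis (step 13) finish the route.
- The target has no stereocentre and no stereogenic double bond, so no stereochemistry has to be set.

Key step: step 4

Remark: LiN(SiMe3)2 and LiN(iPr)2 are taken as commercial THF solutions, and the carbinol carbon of the transient aldol in the key step forms racemic and vanishes on dehydration.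

**Step 1**
Reactants: 1 trimethyldioxinone (2,2,6-trimethyl-4H-1,3-dioxin-4-one)
Product: 3 keto-dioxinone 6-(2-oxopropyl)-2,2-dimethyl-4H-1,3-dioxin-4-one, via lithium dienolate 2 (not isolated)
Conditions: LiN(SiMe3)2, THF, −78 °C; then AcCl (limiting, 0.5 equiv), −78 °C
Reagents that add atoms: acetyl chloride CC(=O)Cl
Why: Kinetic deprotonation at the C6 methyl gives the extended lithium dienolate, which is C-acylated at its γ-terminus by the acid chloride (vinylogous Claisen-type acylation of a dioxinone dienolate), and keeping acetyl chloride limiting lets surplus dienolate take up the more acidic proton of 3 instead of causing double acylation.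

**Step 2**
Reactants: 4 butanoyl chloride
Product: 5 N-methoxy-N-methylbutanamide
Conditions: MeNH(OMe)·HCl, K2CO3, CH2Cl2/H2O, 0 °C to rt
Reagents that add atoms: N,O-dimethylhydroxylamine hydrochloride CNOC.Cl
Why: Schotten–Baumann N-acylation under biphasic carbonate conditions gives the Weinreb amide, an acyl donor mild enough to deliver one butanoyl group to a carbanion without O-acylation or double addition.

**Step 3**
Reactants: 3 keto-dioxinone 6-(2-oxopropyl)-2,2-dimethyl-4H-1,3-dioxin-4-one; 5 N-methoxy-N-methylbutanamide
Product: 7 diketo-dioxinone 6-(2,4-dioxoheptyl)-2,2-dimethyl-4H-1,3-dioxin-4-one, via dilithium dianion 6 (not isolated)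
Conditions: LiN(iPr)2 (2.2 equiv), THF, −78 to −40 °C; then 5, −40 °C; then 1 M HCl
Reagents that add atoms: none
Why: Two equivalents of amide base convert the β-keto-dioxinone into its dianion, whose last-formed and most reactive terminal carbanion is acylated by the Weinreb amide (dianion Claisen condensation), so the new CH2–C(=O) bond forms only at the former acetyl methyl.

**Step 4**
Reactants: 7 diketo-dioxinone 6-(2,4-dioxoheptyl)-2,2-dimethyl-4H-1,3-dioxin-4-one
Product: 9 resorcylate acetonide 7-hydroxy-2,2-dimethyl-5-propyl-4H-1,3-benzodioxin-4-one, via cyclic aldol 8 (not isolated)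
Conditions: Et3N, CH2Cl2, rt
Reagents that add atoms: none
Why: Et3N ionises the C1' methylene between dioxinone C6 and the C2' ketone, the resulting extended dienolate is nucleophilic at dioxinone C5, and C5 adds to the C4' propyl ketone to give aldol 8, which loses water and enolises its remaining ketone to reach the benzene ring. The closest known reaction type is the base-mediated biomimetic aldol aromatisation of diketo-dioxinones to resorcylate acetonides. The single ring closed, carbocyclic ring B, forms in the favoured 6-(enolexo)-exo-trig mode, and the new bond is C1–C6 of ring B (C4a–C5 of the benzodioxinone). No stereocentre results, because the carbinol carbon of 8 becomes sp2 on dehydration. The step needs carbon–carbon aldol closure to win over closure through an enol oxygen to a pyranone, over Claisen-type attack of the C3' carbanion on the lactone carbonyl and over thermal loss of acetone; the acetonide keeps the carboxyl as a weakly electrophilic, non-ionisable vinylogous carbonate, the weak base at room temperature ionises only the doubly activated methylenes, and aromatisation makes the aldol path irreversible. Because the acetonide survives, O2 and the carboxyl stay masked together and only the C4 hydroxyl of ring B (C7–OH of 9) is left free.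

**Step 5**
Reactants: 9 resorcylate acetonide 7-hydroxy-2,2-dimethyl-5-propyl-4H-1,3-benzodioxin-4-one
Product: 10 allyl ether 2,2-dimethyl-7-(prop-2-en-1-yloxy)-5-propyl-4H-1,3-benzodioxin-4-one
Conditions: allyl bromide, K2CO3, acetone, reflux
Reagents that add atoms: allyl bromide C=CCBr
Why: Williamson etherification of the only free hydroxyl blocks O4 with a group that withstands alkoxide and methylation conditions, and it removes the phenoxide that would otherwise deactivate the para lactone carbonyl in step 6.

**Step 6**
Reactants: 10 allyl ether 2,2-dimethyl-7-(prop-2-en-1-yloxy)-5-propyl-4H-1,3-benzodioxin-4-one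
Product: 11 benzyl 2-hydroxy-4-(prop-2-en-1-yloxy)-6-propylbenzoate
Conditions: BnOH, NaH, THF, 0 °C to rt; then 1 M HCl
Reagents that add atoms: benzyl alcohol OCc1ccccc1
Why: In this transesterification of a benzodioxinone, benzyl oxide attacks the acylal-type lactone carbonyl and the ring falls apart irreversibly into the benzyl ester, the O2 phenoxide and acetone, while the allyl ether is inert to the alkoxide.

**Step 7**
Reactants: 11 benzyl 2-hydroxy-4-(prop-2-en-1-yloxy)-6-propylbenzoate
Product: 12 benzyl 2-methoxy-4-(prop-2-en-1-yloxy)-6-propylbenzoate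
Conditions: MeI, K2CO3, DMF, rt
Reagents that add atoms: iodomethane CI
Why: Williamson O-methylation in a dipolar aprotic solvent overcomes the hydrogen bond of O2–H to the ester carbonyl, and O2 is the only nucleophilic site left in 11.

**Step 8**
Reactants: 12 benzyl 2-methoxy-4-(prop-2-en-1-yloxy)-6-propylbenzoate
Product: 13 benzyl 4-hydroxy-2-methoxy-6-propylbenzoate
Conditions: Pd(PPh3)4 (cat.), morpholine, THF, rt
Reagents that add atoms: none
Why: In this Tsuji–Trost-type deallylation, zerovalent palladium ionises the allyl aryl ether to a π-allyl complex and the ester-stabilised phenoxide, morpholine captures the allyl unit, and the benzyl ester and methyl ether are not touched.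

**Step 9**
Reactants: 14 olivetol (5-pentylbenzene-1,3-diol)
Product: 15 1,3-dimethoxy-5-pentylbenzene
Conditions: MeI, K2CO3, acetone, reflux
Reagents that add atoms: iodomethane CI
Why: Double Williamson O-methylation of a resorcinol is routine and leaves no free hydroxyl on ring A.

**Step 10**
Reactants: 15 1,3-dimethoxy-5-pentylbenzene
Product: 17 2,4-dimethoxy-6-pentylbenzaldehyde, via aryl iminium salt 16 (not isolated)
Conditions: POCl3, DMF, 0 to 60 °C; then ice-water
Reagents that add atoms: N,N-dimethylformamide CN(C)C=O; water O
Why: Vilsmeier–Haack formylation attacks the ring position para to one methoxy group and ortho to the other, next to the pentyl chain, in preference to the position squeezed between the two methoxy groups, as is usual for 5-alkylresorcinol dimethyl ethers.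

**Step 11**
Reactants: 17 2,4-dimethoxy-6-pentylbenzaldehyde
Product: 18 2,4-dimethoxy-6-pentylbenzoic acid
Conditions: NaClO2, NaH2PO4, 2-methyl-2-butene, t-BuOH/H2O, rt
Reagents that add atoms: sodium chlorite [Na+].[O-]Cl=O
Why: Pinnick oxidation converts the hindered aldehyde into the acid under mildly acidic conditions, and 2-methyl-2-butene traps the hypochlorous acid that would otherwise chlorinate the electron-rich ring.

**Step 12**
Reactants: 18 2,4-dimethoxy-6-pentylbenzoic acid; 13 benzyl 4-hydroxy-2-methoxy-6-propylbenzoate
Product: 20 benzyl 4-[(2,4-dimethoxy-6-pentylbenzoyl)oxy]-2-methoxy-6-propylbenzoate, via mixed trifluoroacetic anhydride 19 (not isolated)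
Conditions: (CF3CO)2O, toluene, rt
Reagents that add atoms: none
Why: In this mixed-anhydride esterification of a hindered acid, the electron-rich, di-ortho-substituted aroyl trifluoroacetate has strong acylium character and therefore acylates the single free hydroxyl of 13 despite the flanking methoxy and pentyl groups, a method long used for depside bonds.

**Step 13**
Reactants: 20 benzyl 4-[(2,4-dimethoxy-6-pentylbenzoyl)oxy]-2-methoxy-6-propylbenzoate
Product: 21 4-[(2,4-dimethoxy-6-pentylbenzoyl)oxy]-2-methoxy-6-propylbenzoic acid (target)
Conditions: H2 (1 atm), 10% Pd/C, EtOAc, rt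
Reagents that add atoms: none
Why: Catalytic hydrogenolysis cleaves only the benzylic C–O bond, while the aryl ester, the methyl ethers and both arenes are inert under one atmosphere of hydrogen.

**Compound list**
1 | 2,2,6-trimethyl-4H-1,3-dioxin-4-one | CC1=CC(=O)OC(C)(C)O1 | starting material
2 | lithium 2,2-dimethyl-6-methylidene-6H-1,3-dioxin-4-olate (lithium dienolate of 1, not isolated) | [Li+].C=C1C=C([O-])OC(C)(C)O1 | intermediate
3 | 6-(2-oxopropyl)-2,2-dimethyl-4H-1,3-dioxin-4-one | CC(=O)CC1=CC(=O)OC(C)(C)O1 | intermediate
4 | butanoyl chloride | CCCC(=O)Cl | starting material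
5 | N-methoxy-N-methylbutanamide | CCCC(=O)N(C)OC | intermediate
6 | dilithium dianion of 3, drawn as the bis-enolate (not isolated) | [Li+].[Li+].C=C([O-])C=C1C=C([O-])OC(C)(C)O1 | intermediate
7 | 6-(2,4-dioxoheptyl)-2,2-dimethyl-4H-1,3-dioxin-4-one | CCCC(=O)CC(=O)CC1=CC(=O)OC(C)(C)O1 | intermediate
8 | 5-hydroxy-2,2-dimethyl-5-propyl-5,6-dihydro-4H-1,3-benzodioxine-4,7(8H)-dione (racemic cyclic aldol, not isolated) | CCCC1(O)CC(=O)CC2=C1C(=O)OC(C)(C)O2 | intermediate
9 | 7-hydroxy-2,2-dimethyl-5-propyl-4H-1,3-benzodioxin-4-one | CCCc1cc(O)cc2OC(C)(C)OC(=O)c12 | intermediate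
10 | 2,2-dimethyl-7-(prop-2-en-1-yloxy)-5-propyl-4H-1,3-benzodioxin-4-one | CCCc1cc(OCC=C)cc2OC(C)(C)OC(=O)c12 | intermediate
11 | benzyl 2-hydroxy-4-(prop-2-en-1-yloxy)-6-propylbenzoate | CCCc1cc(OCC=C)cc(O)c1C(=O)OCc1ccccc1 | intermediate
12 | benzyl 2-methoxy-4-(prop-2-en-1-yloxy)-6-propylbenzoate | CCCc1cc(OCC=C)cc(OC)c1C(=O)OCc1ccccc1 | intermediate
13 | benzyl 4-hydroxy-2-methoxy-6-propylbenzoate | CCCc1cc(O)cc(OC)c1C(=O)OCc1ccccc1 | intermediate
14 | olivetol (5-pentylbenzene-1,3-diol) | CCCCCc1cc(O)cc(O)c1 | starting material
15 | 1,3-dimethoxy-5-pentylbenzene | CCCCCc1cc(OC)cc(OC)c1 | intermediate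
16 | N-[(2,4-dimethoxy-6-pentylphenyl)methylidene]-N-methylmethanaminium dichlorophosphate (not isolated) | CCCCCc1cc(OC)cc(OC)c1C=[N+](C)C.[O-]P(=O)(Cl)Cl | intermediate
17 | 2,4-dimethoxy-6-pentylbenzaldehyde | CCCCCc1cc(OC)cc(OC)c1C=O | intermediate
18 | 2,4-dimethoxy-6-pentylbenzoic acid | CCCCCc1cc(OC)cc(OC)c1C(=O)O | intermediate
19 | 2,4-dimethoxy-6-pentylbenzoic trifluoroacetic anhydride (not isolated) | CCCCCc1cc(OC)cc(OC)c1C(=O)OC(=O)C(F)(F)F | intermediate
20 | benzyl 4-[(2,4-dimethoxy-6-pentylbenzoyl)oxy]-2-methoxy-6-propylbenzoate | CCCCCc1cc(OC)cc(OC)c1C(=O)Oc1cc(CCC)c(C(=O)OCc2ccccc2)c(OC)c1 | intermediate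
21 | 4-[(2,4-dimethoxy-6-pentylbenzoyl)oxy]-2-methoxy-6-propylbenzoic acid | CCCCCc1cc(OC)cc(OC)c1C(=O)Oc1cc(CCC)c(C(=O)O)c(OC)c1 | target

**Step count**
Total step count: 13.
Longest linear sequence: 9 steps (steps 1, 3, 4, 5, 6, 7, 8, 12, 13).

**Steps most likely to fail**

Step 3. The dianion may be quenched by proton transfer from the more acidic product as it forms. It may also acylate on oxygen, or the product may start to cyclise without control in the strongly basic medium, so the condensation can stall.
- The fallback sets out from 1 and 4 and comes back at 7. It replaces the hard dianion by soft magnesium enolate chemistry.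
- Dienolate 2, made from 1 as in step 1, is acylated with allyl 3-chloro-3-oxopropanoate to give allyl 4-(2,2-dimethyl-4-oxo-4H-1,3-dioxin-6-yl)-3-oxobutanoate F1.
- MgCl2 and pyridine in CH2Cl2 enolise the β-keto ester methylene of this compound. Butanoyl chloride 4 then acylates it on carbon to give allyl 2-[(2,2-dimethyl-4-oxo-4H-1,3-dioxin-6-yl)acetyl]-3-oxohexanoate F2.
- Pd(PPh3)4 with morpholine in THF removes the allyl group. The resulting 2-[(2,2-dimethyl-4-oxo-4H-1,3-dioxin-6-yl)acetyl]-3-oxohexanoic acid F3 should lose carbon dioxide at room temperature to give 7.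

Step 4. Closure through an enol oxygen, Claisen-type closure onto the lactone carbonyl, a stalled dehydration of the aldol, or loss of acetone could compete with the aldol aromatisation.
- The fallback sets out from 7 and comes back at 11. It takes the mask off before the cyclisation instead of after it, while the same C1–C6 bond is still made by an aldol closure.
- Heating 7 with benzyl alcohol in toluene at 110 °C causes retro-[4+2] loss of acetone to the acylketene dec-1-ene-1,3,5,7-tetrone F4. Benzyl alcohol traps it as benzyl 3,5,7-trioxodecanoate F5.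
- Cs2CO3 in CH2Cl2/i-PrOH followed by acidification closes and dehydrates the ring to benzyl 2,4-dihydroxy-6-propylbenzoate F6.
- Since O2–H is hydrogen-bonded to the ester carbonyl, one equivalent of allyl bromide with K2CO3 in acetone should alkylate O4 only. This gives 11 and makes steps 5 and 6 unnecessary.

Step 12. Acyl transfer from the di-ortho-substituted acid may be slow. Trifluoroacetylation of the phenol and Friedel–Crafts C-acylation of the electron-rich rings by the acylium-like species could then take over in the acidic medium.
- The fallback sets out from 18 and 13 and comes back at 20. It moves from acid-promoted acylium chemistry to an anionic acyl substitution in which both partners are activated beforehand.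
- Acid 18 is converted with oxalyl chloride and catalytic DMF in CH2Cl2 into 2,4-dimethoxy-6-pentylbenzoyl chloride F7, which is freed of volatiles.
- Phenol 13 is deprotonated with NaH in THF to sodium 4-[(benzyloxy)carbonyl]-3-methoxy-5-propylphenolate F8.
- The two are combined at 0 °C to rt to give 20.

**Further compounds**
F1 | step 3 | allyl 4-(2,2-dimethyl-4-oxo-4H-1,3-dioxin-6-yl)-3-oxobutanoate | C=CCOC(=O)CC(=O)CC1=CC(=O)OC(C)(C)O1
F2 | step 3 | allyl 2-[(2,2-dimethyl-4-oxo-4H-1,3-dioxin-6-yl)acetyl]-3-oxohexanoate (enolisable methine, no defined configuration) | CCCC(=O)C(C(=O)OCC=C)C(=O)CC1=CC(=O)OC(C)(C)O1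
F3 | step 3 | 2-[(2,2-dimethyl-4-oxo-4H-1,3-dioxin-6-yl)acetyl]-3-oxohexanoic acid | CCCC(=O)C(C(=O)O)C(=O)CC1=CC(=O)OC(C)(C)O1
F4 | step 4 | dec-1-ene-1,3,5,7-tetrone (acylketene) | CCCC(=O)CC(=O)CC(=O)C=C=O
F5 | step 4 | benzyl 3,5,7-trioxodecanoate | CCCC(=O)CC(=O)CC(=O)CC(=O)OCc1ccccc1
F6 | step 4 | benzyl 2,4-dihydroxy-6-propylbenzoate | CCCc1cc(O)cc(O)c1C(=O)OCc1ccccc1
F7 | step 12 | 2,4-dimethoxy-6-pentylbenzoyl chloride | CCCCCc1cc(OC)cc(OC)c1C(=O)Cl
F8 | step 12 | sodium 4-[(benzyloxy)carbonyl]-3-methoxy-5-propylphenolate | [Na+].[O-]c1cc(CCC)c(C(=O)OCc2ccccc2)c(OC)c1
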